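Oxolane numbering is used throughout: O1, C2 (chain), C3 (CO2H), C4 (=CH2), C5 (C=O).
Retrosynthesis: cut first the exocyclic C4=CH2 (carboxylation, then decarboxylative Mannich methylenation), then the O1–C2 bond of the γ-lactone, then the chain alkene C9'=C10' (cross-metathesis, later hydrogenated), and last C2–C3 together with the C2–O bond of a β-lactone (ketene–aldehyde cyclocondensation).
Enabling feature: C2 is β to the C3 carboxyl and γ to the C5 carboxyl, so the C3 carboxyl can hold the C2 oxygen in a strained oxetan-2-one (temporary ring and leaving group) while the C4–C5 carboxylate arm displaces it at C2 and closes the five-membered lactone.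
Forward: (S)-propylene oxide gives the chain end; undec-10-enal and benzyl succinyl chloride give the cis β-lactone; cross-metathesis joins the chain; hydrogenation frees the acid; ring expansion builds the γ-lactone; methylenation comes last.
Stereochemistry: the remote carbinol is bought; C2 and C3 are set together (cis) by the cinchona catalyst; the ring expansion inverts C2 stereospecifically, which turns the cis β-lactone into the cis (2S,3S) γ-lactone.

Key step: step 6

Assumption: O-trimethylsilylquinidine is taken to give the (2R,3S) enantiomer of 8 (sense of induction by analogy with related cinchona-catalysed ketene cycloadditions); the pseudoenantiomeric O-trimethylsilylquinine would give the antipode.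

Step 1
Reactants: 1 (S)-2-methyloxirane; 2 but-3-en-1-ylmagnesium bromide
Product: 3 (2S)-hept-6-en-2-ol
Conditions: CuI (10 mol %), THF, −30 → 0 °C; then 1 M HCl
Reagents that add atoms: none
Why: Copper-catalysed Grignard opening of a terminal epoxide is an SN2 attack at the unsubstituted carbon, so the purchased (S) carbinol centre should be carried over unchanged.

Step 2
Reactants: 4 4-(benzyloxy)-4-oxobutanoic acid
Product: 5 benzyl 4-chloro-4-oxobutanoate
Conditions: (COCl)2, DMF (cat.), CH2Cl2, 0 → 23 °C; concentrate, use crude
Reagents that add atoms: oxalyl chloride, ClC(=O)C(=O)Cl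
Why: Acid chloride formation through the Vilsmeier-type chloroiminium is routine and should leave the benzyl ester untouched.

Step 3
Reactants: 5 benzyl 4-chloro-4-oxobutanoate; 6 undec-10-enal
Product: 8 benzyl 2-[(2R,3S)-2-(dec-9-en-1-yl)-4-oxooxetan-3-yl]acetate, via ketene benzyl 4-oxobut-3-enoate 7 (not isolated)
Conditions: O-trimethylsilylquinidine (10 mol %), LiClO4, iPr2NEt, CH2Cl2/Et2O, −78 °C, slow addition of 5 (2 equiv)
Reagents that add atoms: none
Why: Catalytic asymmetric ketene–aldehyde [2+2] cyclocondensation, in which the cinchona catalyst adds to ketene 7 to give a (Z)-acylammonium enolate that attacks the LiClO4-activated aldehyde through a closed aldol-type transition state and then lactonises, so both ring stereocentres should be set cis under catalyst control.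

Step 4
Reactants: 8 benzyl 2-[(2R,3S)-2-(dec-9-en-1-yl)-4-oxooxetan-3-yl]acetate; 3 (2S)-hept-6-en-2-ol
Product: 9 benzyl 2-[(2R,3S)-2-[(9E,14S)-14-hydroxypentadec-9-en-1-yl]-4-oxooxetan-3-yl]acetate (E/Z mixture expected, E drawn)
Conditions: 3 (3 equiv), second-generation Grubbs catalyst RuCl2(=CHPh)(PCy3)(H2IMes) (5 mol %), CH2Cl2, 40 °C
Reagents that add atoms: none
Why: Olefin cross-metathesis of two unhindered terminal alkenes is driven by loss of ethene and by the excess of 3; the β-lactone, ester and free alcohol are inert to the ruthenium carbene, and the alkene geometry is irrelevant because step 5 saturates it.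

Step 5
Reactants: 9 benzyl 2-[(2R,3S)-2-[(9E,14S)-14-hydroxypentadec-9-en-1-yl]-4-oxooxetan-3-yl]acetate
Product: 10 2-[(2R,3S)-2-[(14S)-14-hydroxypentadecyl]-4-oxooxetan-3-yl]acetic acid
Conditions: H2 (1 atm), 10% Pd/C, EtOAc, 23 °C; filter, use crude
Reagents that add atoms: none
Why: Heterogeneous hydrogenation should saturate the chain alkene and hydrogenolyse the benzyl ester in one neutral operation that leaves the β-lactone and all stereocentres untouched.

Step 6
Reactants: 10 2-[(2R,3S)-2-[(14S)-14-hydroxypentadecyl]-4-oxooxetan-3-yl]acetic acid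
Product: 11 (2S,3S)-2-[(14S)-14-hydroxypentadecyl]-5-oxooxolane-3-carboxylic acid
Conditions: Cs2CO3 (0.55 equiv), DMF (0.02 M), 23 → 40 °C; then 1 M HCl
Reagents that add atoms: none
Why: Deprotonation gives the cesium carboxylate of the CH2CO2H arm, whose oxygen attacks the alkyl carbon of the oxetanone (the future C2) from the side opposite the ring C–O bond, so the four-membered lactone opens by alkyl–oxygen cleavage while the five-membered lactone closes and the former β-lactone carbonyl is released as the C3 carboxylate. The closest known reaction type is the SN2 opening of β-lactones at the β-carbon by carboxylate salts (the propagation step of carboxylate-initiated β-lactone polymerisation), which runs with inversion; here it is intramolecular. The γ-lactone closes in the 5-exo-tet mode, with the nucleophile able to reach close to the backside trajectory, and is driven by release of four-ring strain. No new stereocentre is created: C2 is inverted stereospecifically by the backside displacement and C3 is untouched, so the cis β-lactone should give the cis (2S,3S) γ-lactone, which acyl lactonisation of the same stereodiad (retention, trans) cannot give. The step needs alkyl–oxygen over acyl–oxygen cleavage and substitution over eliminative opening: addition of a weakly basic carboxylate to the lactone carbonyl is reversible, the ring C–O bond lies in the nodal plane of any β-lactone enolate so E1cB is stereoelectronically disfavoured, and only half an equivalent of mild base at high dilution is used.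

Step 7
Reactants: 11 (2S,3S)-2-[(14S)-14-hydroxypentadecyl]-5-oxooxolane-3-carboxylic acid
Product: 12 (2S,3S)-2-[(14S)-14-hydroxypentadecyl]-5-oxooxolane-3,4-dicarboxylic acid (C4 epimers)
Conditions: MeOMgOCO2Me (2 M in DMF, excess), 130 °C; then cold 6 M HCl; extract, use at once
Reagents that add atoms: methoxymagnesium methyl carbonate, CO[Mg]OC(=O)OC
Why: α-Carboxylation of the lactone through a magnesium-chelated enolate–carboxylate should occur only at C4, because the C3 carboxylate shields the adjacent C3–H from deprotonation (cis relationship kept) and the free alcohol is only reversibly carbonated; the new C4 centre is uncontrolled and is destroyed in step 8.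

Step 8
Reactants: 12 (2S,3S)-2-[(14S)-14-hydroxypentadecyl]-5-oxooxolane-3,4-dicarboxylic acid
Product: 14 (2S,3S)-2-[(14S)-14-hydroxypentadecyl]-4-methylidene-5-oxooxolane-3-carboxylic acid (target), via Mannich base 13 (not isolated)
Conditions: 37% aq HCHO, PhNHMe, NaOAc, AcOH, 23 °C
Reagents that add atoms: formaldehyde, C=O
Why: Decarboxylative Mannich methylenation, in which the malonic-type acid condenses with the iminium from formaldehyde and N-methylaniline and Mannich base 13 loses CO2 and the amine, should give the exocyclic alkene under buffered conditions too mild for C3 epimerisation or migration of the double bond into the ring.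

Compound list
1 | (S)-2-methyloxirane [(S)-propylene oxide] | C[C@H]1CO1 | starting material
2 | but-3-en-1-ylmagnesium bromide (THF solution) | C=CCC[Mg]Br | starting material
3 | (2S)-hept-6-en-2-ol | C[C@H](O)CCCC=C | intermediate
4 | 4-(benzyloxy)-4-oxobutanoic acid (monobenzyl succinate) | OC(=O)CCC(=O)OCc1ccccc1 | starting material
5 | benzyl 4-chloro-4-oxobutanoate | ClC(=O)CCC(=O)OCc1ccccc1 | intermediate
6 | undec-10-enal | C=CCCCCCCCCC=O | starting material
7 | benzyl 4-oxobut-3-enoate (ketene) | O=C=CCC(=O)OCc1ccccc1 | intermediate (not isolated)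
8 | benzyl 2-[(2R,3S)-2-(dec-9-en-1-yl)-4-oxooxetan-3-yl]acetate | O=C1O[C@H](CCCCCCCCC=C)[C@@H]1CC(=O)OCc1ccccc1 | intermediate
9 | benzyl 2-[(2R,3S)-2-[(9E,14S)-14-hydroxypentadec-9-en-1-yl]-4-oxooxetan-3-yl]acetate | O=C1O[C@H](CCCCCCCC/C=C/CCC[C@H](C)O)[C@@H]1CC(=O)OCc1ccccc1 | intermediate
10 | 2-[(2R,3S)-2-[(14S)-14-hydroxypentadecyl]-4-oxooxetan-3-yl]acetic acid | O=C1O[C@H](CCCCCCCCCCCCC[C@H](C)O)[C@@H]1CC(=O)O | intermediate
11 | (2S,3S)-2-[(14S)-14-hydroxypentadecyl]-5-oxooxolane-3-carboxylic acid | O=C1C[C@H](C(=O)O)[C@H](CCCCCCCCCCCCC[C@H](C)O)O1 | intermediate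
12 | (2S,3S)-2-[(14S)-14-hydroxypentadecyl]-5-oxooxolane-3,4-dicarboxylic acid (C4 unassigned) | O=C1C(C(=O)O)[C@H](C(=O)O)[C@H](CCCCCCCCCCCCC[C@H](C)O)O1 | intermediate
13 | (2S,3S)-2-[(14S)-14-hydroxypentadecyl]-4-{[methyl(phenyl)amino]methyl}-5-oxooxolane-3,4-dicarboxylic acid (C4 unassigned) | O=C1C(CN(C)c2ccccc2)(C(=O)O)[C@H](C(=O)O)[C@H](CCCCCCCCCCCCC[C@H](C)O)O1 | intermediate (not isolated)
14 | (2S,3S)-2-[(14S)-14-hydroxypentadecyl]-4-methylidene-5-oxooxolane-3-carboxylic acid | C=C1C(=O)O[C@@H](CCCCCCCCCCCCC[C@H](C)O)[C@H]1C(=O)O | target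

Total step count: 8. Longest linear sequence: 7 (steps 2 to 8, from 4).

Steps most likely to fail

Step 6. The carboxylate may add to the β-lactone carbonyl instead of the alkyl carbon, and acyl transfer followed by re-lactonisation with retention would then give the trans series; base-induced eliminative opening of the four-membered ring is the other risk. The fallback sets out from 9 and does the inversion intermolecularly, before any internal carboxylate exists. CsOAc with 18-crown-6 in DMF should open the β-lactone at the alkyl carbon with inversion to give (2S)-2-[(1S,10E,15S)-1-(acetyloxy)-15-hydroxyhexadec-10-en-1-yl]-4-(benzyloxy)-4-oxobutanoic acid F1. Hydrogenation over 10% Pd/C should saturate the alkene and cleave the benzyl ester to give (2S)-2-[(1S,15S)-1-(acetyloxy)-15-hydroxyhexadecyl]butanedioic acid F2. K2CO3 in MeOH should remove the acetate to give (2S)-2-[(1S,15S)-1,15-dihydroxyhexadecyl]butanedioic acid F3, which on acidification should lactonise through the γ-carboxyl with retention and so come back to the route at 11.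

Step 3. The ester-bearing ketene may dimerise or react sluggishly with the enolisable aldehyde, and cis- or enantio-control may erode. The fallback sets out from 5 and 6 and builds the same stereodiad by an auxiliary-controlled aldol. Acylation of lithiated (4S)-4-benzyl-1,3-oxazolidin-2-one (n-BuLi, THF, −78 °C) with 5 should give benzyl 4-[(4S)-4-benzyl-2-oxo-1,3-oxazolidin-3-yl]-4-oxobutanoate F4. The Evans syn-aldol (Bu2BOTf, iPr2NEt, CH2Cl2, −78 °C, then 6) should give benzyl (3S,4R)-3-[(4S)-4-benzyl-2-oxo-1,3-oxazolidine-3-carbonyl]-4-hydroxytetradec-13-enoate F5. LiOH/H2O2 at 0 °C should release (2S,3R)-2-[2-(benzyloxy)-2-oxoethyl]-3-hydroxytridec-12-enoic acid F6. Carboxyl activation with PhSO2Cl in pyridine should close the β-lactone with retention and come back to the route at 8.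

Step 7. Long heating in the basic magnesium medium may epimerise the cis acid or stall before full carboxylation, and the malonic-type product may decarboxylate during work-up. The fallback sets out from 11 and replaces the thermal carboxylation by low-temperature enolate aminomethylation. LiN(SiMe3)2 (3.3 equiv, THF, −78 °C) followed by Eschenmoser's salt (CH2=NMe2+ I−) should give (2S,3S)-4-[(dimethylamino)methyl]-2-[(14S)-14-hydroxypentadecyl]-5-oxooxolane-3-carboxylic acid F7. MeI in MeOH should give {[(4S,5S)-4-carboxy-5-[(14S)-14-hydroxypentadecyl]-2-oxooxolan-3-yl]methyl}trimethylazanium iodide F8. Aqueous NaHCO3/EtOAc should then eliminate trimethylamine and come back to the route at 14.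

Further compounds
F1 | step 6 | (2S)-2-[(1S,10E,15S)-1-(acetyloxy)-15-hydroxyhexadec-10-en-1-yl]-4-(benzyloxy)-4-oxobutanoic acid | CC(=O)O[C@@H](CCCCCCCC/C=C/CCC[C@H](C)O)[C@H](CC(=O)OCc1ccccc1)C(=O)O
F2 | step 6 | (2S)-2-[(1S,15S)-1-(acetyloxy)-15-hydroxyhexadecyl]butanedioic acid | CC(=O)O[C@@H](CCCCCCCCCCCCC[C@H](C)O)[C@H](CC(=O)O)C(=O)O
F3 | step 6 | (2S)-2-[(1S,15S)-1,15-dihydroxyhexadecyl]butanedioic acid | O[C@@H](CCCCCCCCCCCCC[C@H](C)O)[C@H](CC(=O)O)C(=O)O
F4 | step 3 | benzyl 4-[(4S)-4-benzyl-2-oxo-1,3-oxazolidin-3-yl]-4-oxobutanoate | O=C(CCC(=O)OCc1ccccc1)N1[C@@H](Cc2ccccc2)COC1=O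
F5 | step 3 | benzyl (3S,4R)-3-[(4S)-4-benzyl-2-oxo-1,3-oxazolidine-3-carbonyl]-4-hydroxytetradec-13-enoate | O=C([C@@H](CC(=O)OCc1ccccc1)[C@H](O)CCCCCCCCC=C)N1[C@@H](Cc2ccccc2)COC1=O
F6 | step 3 | (2S,3R)-2-[2-(benzyloxy)-2-oxoethyl]-3-hydroxytridec-12-enoic acid | O=C(O)[C@@H](CC(=O)OCc1ccccc1)[C@H](O)CCCCCCCCC=C
F7 | step 7 | (2S,3S)-4-[(dimethylamino)methyl]-2-[(14S)-14-hydroxypentadecyl]-5-oxooxolane-3-carboxylic acid (C4 unassigned) | CN(C)CC1C(=O)O[C@@H](CCCCCCCCCCCCC[C@H](C)O)[C@H]1C(=O)O
F8 | step 7 | {[(4S,5S)-4-carboxy-5-[(14S)-14-hydroxypentadecyl]-2-oxooxolan-3-yl]methyl}trimethylazanium iodide (C3 unassigned) | C[N+](C)(C)CC1C(=O)O[C@@H](CCCCCCCCCCCCC[C@H](C)O)[C@H]1C(=O)O.[I-]
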